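| flask | substrate | coupling partner | remark | time |
|---|---|---|---|---|
| dusk | 0.17 M | 0.75 M | run made earlier |  |
| summer | 0.38 M | 0.75 M | run made earlier |  |
| spring | 0.25 M | 1.1 M | run made earlier |  |
| flask | 0.25 M | 0.750 M |  | 5.0 min |

| run | time / min | target / % | isomer of the product A / % | substrate / % |
|---|---|---|---|---|
| dusk | 0.417 | 26.5 | 18.0 | 48.7 |
| dusk | 1.33 | 33.2 | 26.9 | 16.1 |
| dusk | 2.50 | 34.3 | 25.6 | 7.9 |
| dusk | 4.00 | 36.9 | 22.4 | 6.6 |
| dusk | 5.00 | 37.5 | 20.2 | 6.1 |
| summer | 0.417 | 24.2 | 15.9 | 51.8 |
| summer | 0.833 | 28.6 | 23.5 | 31.8 |
| summer | 1.33 | 31.5 | 25.2 | 20.8 |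
| summer | 2.50 | 32.3 | 24.6 | 12.0 |
| summer | 5.00 | 36.4 | 21.0 | 8.3 |
| spring | 1.00 | 35.3 | 28.4 | 12.8 |
| spring | 2.00 | 34.5 | 26.3 | 5.2 |
| spring | 3.00 | 36.1 | 25.0 | 4.7 |
| spring | 4.00 | 37.3 | 22.9 | 4.0 |
| spring | 5.00 | 37.0 | 19.6 | 3.9 |

(readings scatter by 0.5 percentage points)

* ratio of target to isomer of the product A at 0.50 s
* ratio of target to isomer of the product A at 12 s
* ratio of target to isomer of the product A at 5.0 min
* which of target and isomer of the product A there is more of at 5.0 min

The substrate charged stays in four species, so isomer of the product B is the percentage missing from each reading. Target and isomer of the product B together count what the target coupling has made. Both couplings consume the same pair; taken as first order in each, their rates stand in a ratio free of concentrations.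

The first dusk and summer readings give, on average, for (target + isomer of the product B) / isomer of the product A:

1.94 at 0.417 min

This is the weak link. At 1.33 min the same two runs give 2.13, higher than at the first reading, a drift that fits the listed return of isomer of the product A. Run back along that line to time zero, the readings give an estimate of the branching ratio, the selectivity factor of the two couplings:

1.85

Target meanwhile leaks into isomer of the product B. At the first readings, isomer of the product B over target averages 0.296. Taking that share as growing in proportion to time, and dividing the branching ratio by one plus the share: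

at 0.50 s: 1.84

at 12 s: 1.62

For 5.0 min, dusk and summer share this flask's coupling partner charge and bracket its substrate. Their last ratios average 1.79, so this reckoning puts target ahead in the flask.

The forecast says 1.95, 1.72 and 1.8, with target ahead; its early value, above this reckoning, rests on the first readings, “which I take as the kinetic branching ratio”.

The flask gives 1.79, 1.62 and 1.83, with target at 37.2 % and isomer of the product A at 20.3 %. The forward step from target alone has a half-life of 0.55 min, short against 5.0 min. In this flask at 0.500 min, the branching ratio times the 19.1 % of isomer of the product A gives 35.4 % for target and isomer of the product B together; the flask holds 27.3 % and 8.88 %.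

    substrate + coupling partner ⇌ isomer of the product A (K = 3.70 /M, k = 0.0150 /M/s)
    substrate + coupling partner ⇌ target (K = 20.0 /M, k = 0.0270 /M/s)
    target ⇌ isomer of the product B (K = 1.00, k = 0.0210 /s)

For the same flask with 0.19 M of coupling partner, the reckoning contains no concentration, so the estimated branching ratio and the share carry over and it again gives 1.84 and 1.62. The computed ratios there are 1.79 and 1.63, and at 5.0 min 1.68, with target still ahead.

The readings are simulated for substances that don't exist.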